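The flavone is cut at the C4–C4a bond of the pyranone (ring C). An intramolecular Friedel–Crafts acylation of a β-aryloxycinnamic acid makes that bond and closes ring C in one operation, turning the carboxyl carbon into the C4 carbonyl. The step exploits ring A: C4a is the only unsubstituted carbon ortho to the ether oxygen O1, because C8 carries a methoxy group, and it lies para to the C7 methoxy group, so the tethered acylium carbon has a single, strongly activated site. The precursor is a (Z)-3-aryloxy-3-arylacrylic acid with the 2,3-dimethoxyphenoxy group and ring B on C-β and the 3'-hydroxyl masked as a deactivating tosylate.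

Key step: step 6

Remark: the phenol addition should give mainly the Z enol ether. The ester, the acid and the activated acid are drawn as Z, and any E isomer would be carried along, because the two geometries interconvert in the acid of the key step. "Tosyloxy" stands for (4-methylphenyl)sulfonyloxy throughout.

Step 1
Reactants: 1 3-hydroxy-4,5-dimethoxybenzaldehyde; 2 dimethyl (1-diazo-2-oxopropyl)phosphonate (Ohira–Bestmann reagent)
Product: 3 5-ethynyl-2,3-dimethoxyphenol
Conditions: K2CO3 (3 equiv), MeOH, 0 °C to rt; aq. NH4Cl work-up
Reagents that add atoms: dimethyl (1-diazo-2-oxopropyl)phosphonate (2), COP(=O)(OC)C(=[N+]=[N-])C(C)=O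
Why: Seyferth–Gilbert homologation in the Ohira–Bestmann variant, in which methanolysis of 2 releases the diazomethylphosphonate anion that olefinates the aldehyde and, after loss of N2 and a 1,2-hydrogen shift, leaves the terminal alkyne; the phenoxide is meta to the formyl group and does not quench its electrophilicity, and no sulfonate is present yet to suffer methanolysis.

Step 2
Reactants: 3 5-ethynyl-2,3-dimethoxyphenol; 4 4-methylbenzenesulfonyl chloride
Product: 5 5-ethynyl-2,3-dimethoxyphenyl 4-methylbenzenesulfonate
Conditions: Et3N, DMAP (cat.), CH2Cl2, 0 °C to rt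
Reagents that add atoms: 4-methylbenzenesulfonyl chloride (4), Cc1ccc(S(Cl)(=O)=O)cc1
Why: O-sulfonylation of a phenol under amine base, which installs a group that should survive the later base and strong-acid steps and that withdraws electron density from ring B.

Step 3
Reactants: 5 5-ethynyl-2,3-dimethoxyphenyl 4-methylbenzenesulfonate; 6 methyl chloroformate
Product: 8 methyl 3-[3,4-dimethoxy-5-(tosyloxy)phenyl]prop-2-ynoate, via lithium acetylide 7 (not isolated)
Conditions: LiN(SiMe3)2 (1.05 equiv), THF, −78 °C; then ClCO2Me (1.5 equiv), −78 °C to 0 °C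
Reagents that add atoms: methyl chloroformate (6), COC(=O)Cl
Why: Deprotonation of a terminal alkyne and C-acylation of the acetylide with a chloroformate is the standard alkynoate synthesis, and the non-nucleophilic amide base should leave the sulfonate sulfur untouched where an alkyllithium might attack it.

Step 4
Reactants: 8 methyl 3-[3,4-dimethoxy-5-(tosyloxy)phenyl]prop-2-ynoate; 9 2,3-dimethoxyphenol
Product: 10 methyl (2Z)-3-(2,3-dimethoxyphenoxy)-3-[3,4-dimethoxy-5-(tosyloxy)phenyl]prop-2-enoate
Conditions: Cs2CO3 (0.3 equiv), DMF, 50 °C
Reagents that add atoms: none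
Why: Base-catalysed oxa-Michael addition of a phenol to an arylpropiolate, in which the oxygen attacks the β-carbon (the only position giving an ester-stabilised anion) and anti protonation should give mainly the Z enol ether, while the moderate temperature keeps sulfonyl transfer to the phenoxide slow.

Step 5
Reactants: 10 methyl (2Z)-3-(2,3-dimethoxyphenoxy)-3-[3,4-dimethoxy-5-(tosyloxy)phenyl]prop-2-enoate
Product: 11 (2Z)-3-(2,3-dimethoxyphenoxy)-3-[3,4-dimethoxy-5-(tosyloxy)phenyl]prop-2-enoic acid
Conditions: LiOH·H2O (3 equiv), THF/H2O (3:1), rt; then 1 M HCl, 0 °C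
Reagents that add atoms: lithium hydroxide (its oxygen becomes a carboxyl oxygen), [Li+].[OH-]
Why: Saponification of a methyl ester by acyl–oxygen cleavage, where at room temperature hydroxide attack on the ester carbonyl should outpace attack on the aryl sulfonate or on the β-carbon, and cold acidification should free the acid without hydrolysing the enol ether.

Step 6
Reactants: 11 (2Z)-3-(2,3-dimethoxyphenoxy)-3-[3,4-dimethoxy-5-(tosyloxy)phenyl]prop-2-enoic acid
Product: 13 5-(7,8-dimethoxy-4-oxo-4H-chromen-2-yl)-2,3-dimethoxyphenyl 4-methylbenzenesulfonate, via acyl methanesulfonate 12 (not isolated)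
Conditions: Eaton's reagent (P2O5 in MeSO3H, about 1:10 by weight), rt to 45 °C; then ice-water
Reagents that add atoms: none
Why: P2O5/MeSO3H dehydrates the carboxylic acid to the acyl methanesulfonate 12, which ionises to an acylium ion; C4a of the aryloxy ring attacks its carbon (the future C4) and loss of the C4a proton restores the aromaticity of ring A. The closest known reaction type is the intramolecular Friedel–Crafts acylation of β-aryloxyacrylic and β-aryloxycinnamic acids to chromones and flavones (Ruhemann-type flavone synthesis). Ring C closes as a six-membered ring in the 6-exo mode at the acyl carbon (exo-trig on 12, exo-dig on the free acylium ion), the carbonyl oxygen staying outside the ring. No stereocentre is formed, and the alkene geometry is not critical: the Z acid has the carboxyl group cis to the aryloxy group as required, and any E acid should reach it by reversible protonation at C-α in the strong acid. The site selectivity needed on ring A is secured by the substitution pattern, since C4a is the sole free position ortho to O1 and is para to the C7 methoxy group. The selectivity for ring A over ring B (closure there would need the E acid and a five-membered ring, giving an indenone) is secured by the six-membered transition state, the greater nucleophilicity of ring A and the electron-withdrawing tosylate on ring B, which is itself stable to the non-nucleophilic acid.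

Step 7
Reactants: 13 5-(7,8-dimethoxy-4-oxo-4H-chromen-2-yl)-2,3-dimethoxyphenyl 4-methylbenzenesulfonate
Product: 14 3'-hydroxy-4',5',7,8-tetramethoxyflavone
Conditions: K2CO3 (5 equiv), MeOH/THF (2:1), 65 °C; then 1 M HCl
Reagents that add atoms: none
Why: Methanolysis of an aryl sulfonate ester, in which methoxide attacks the sulfonyl sulfur and expels the ring B phenoxide, while the four methyl ethers and the pyranone should be inert to carbonate in methanol.

Compound list
1 | 3-hydroxy-4,5-dimethoxybenzaldehyde | COc1cc(C=O)cc(O)c1OC | starting material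
2 | dimethyl (1-diazo-2-oxopropyl)phosphonate (Ohira–Bestmann reagent) | COP(=O)(OC)C(=[N+]=[N-])C(C)=O | starting material
3 | 5-ethynyl-2,3-dimethoxyphenol | COc1cc(C#C)cc(O)c1OC | intermediate
4 | 4-methylbenzenesulfonyl chloride | Cc1ccc(S(Cl)(=O)=O)cc1 | starting material
5 | 5-ethynyl-2,3-dimethoxyphenyl 4-methylbenzenesulfonate | COc1cc(C#C)cc(OS(=O)(=O)c2ccc(C)cc2)c1OC | intermediate
6 | methyl chloroformate | COC(=O)Cl | starting material
7 | lithium 2-[3,4-dimethoxy-5-(tosyloxy)phenyl]ethynide, the lithium acetylide of 5 (formed and consumed in step 3) | COc1cc(C#C[Li])cc(OS(=O)(=O)c2ccc(C)cc2)c1OC | intermediate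
8 | methyl 3-[3,4-dimethoxy-5-(tosyloxy)phenyl]prop-2-ynoate | COC(=O)C#Cc1cc(OC)c(OC)c(OS(=O)(=O)c2ccc(C)cc2)c1 | intermediate
9 | 2,3-dimethoxyphenol | COc1cccc(O)c1OC | starting material
10 | methyl (2Z)-3-(2,3-dimethoxyphenoxy)-3-[3,4-dimethoxy-5-(tosyloxy)phenyl]prop-2-enoate | COc1cccc(O/C(=C\C(=O)OC)c2cc(OC)c(OC)c(OS(=O)(=O)c3ccc(C)cc3)c2)c1OC | intermediate
11 | (2Z)-3-(2,3-dimethoxyphenoxy)-3-[3,4-dimethoxy-5-(tosyloxy)phenyl]prop-2-enoic acid | COc1cccc(O/C(=C\C(=O)O)c2cc(OC)c(OC)c(OS(=O)(=O)c3ccc(C)cc3)c2)c1OC | intermediate
12 | (2Z)-3-(2,3-dimethoxyphenoxy)-3-[3,4-dimethoxy-5-(tosyloxy)phenyl]prop-2-enoic methanesulfonic anhydride (formed and consumed in step 6) | COc1cccc(O/C(=C\C(=O)OS(C)(=O)=O)c2cc(OC)c(OC)c(OS(=O)(=O)c3ccc(C)cc3)c2)c1OC | intermediate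
13 | 5-(7,8-dimethoxy-4-oxo-4H-chromen-2-yl)-2,3-dimethoxyphenyl 4-methylbenzenesulfonate | COc1cc(-c2cc(=O)c3ccc(OC)c(OC)c3o2)cc(OS(=O)(=O)c2ccc(C)cc2)c1OC | intermediate
14 | 3'-hydroxy-4',5',7,8-tetramethoxyflavone, 2-(3-hydroxy-4,5-dimethoxyphenyl)-7,8-dimethoxy-4H-chromen-4-one | COc1cc(-c2cc(=O)c3ccc(OC)c(OC)c3o2)cc(O)c1OC | target

Total step count: 7. Longest linear sequence: 7 steps (1 to 14).

Steps most likely to fail

Step 6. The ring closure could lose out to intermolecular acylation or methanesulfonylation of the electron-rich aryloxy ring, or to acid cleavage of the aryl vinyl ether by adventitious water before the acylium ion is captured. Fallback: setting out from 1, a Claisen–Schmidt condensation with commercial 1-(2-hydroxy-3,4-dimethoxyphenyl)ethanone (CC(=O)c1ccc(OC)c(OC)c1O; KOH, EtOH, rt) should give the chalcone (2E)-1-(2-hydroxy-3,4-dimethoxyphenyl)-3-(3-hydroxy-4,5-dimethoxyphenyl)prop-2-en-1-one F1. Oxidative cyclisation of this 2'-hydroxychalcone (I2 cat., DMSO, 120 °C) would then come back to the route at 14. In this approach C4–C4a is present from the start and ring C is closed at O1–C2 instead, so no acylation of ring A is needed.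

Step 5. Hydroxide could attack the sulfonate sulfur, removing the tosyl group too early, or add to the β-carbon, expelling the phenoxide and leading to decarboxylation. Fallback: setting out from 5, the acetylide 7 would be generated as in step 3 and trapped with allyl chloroformate (C=CCOC(=O)Cl) to give prop-2-en-1-yl 3-[3,4-dimethoxy-5-(tosyloxy)phenyl]prop-2-ynoate F2. Addition of 9 under the conditions of step 4 should give prop-2-en-1-yl (2Z)-3-(2,3-dimethoxyphenoxy)-3-[3,4-dimethoxy-5-(tosyloxy)phenyl]prop-2-enoate F3. Tsuji–Trost deallylation (Pd(PPh3)4 cat., a zerovalent palladium complex, morpholine, THF, rt) would transfer the allyl group to the amine and come back to the route at 11 without any hydroxide.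

Step 4. Conjugate addition of the ortho-substituted phenoxide to the donor-substituted arylpropiolate may be slow, and raising the temperature invites sulfonyl transfer from ring B to the phenoxide. Fallback: setting out from 8, anti hydroiodination (NaI, AcOH, 70 °C) should give methyl (2Z)-3-iodo-3-[3,4-dimethoxy-5-(tosyloxy)phenyl]prop-2-enoate F4. Copper-catalysed Ullmann-type vinylation of 9 (CuI cat., N,N-dimethylglycine, Cs2CO3, 1,4-dioxane, 80 °C) proceeds with retention of alkene geometry and would come back to the route at 10. The C–O bond is then made by coupling at a vinyl iodide and no longer depends on the Michael reactivity of the triple bond.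

Further compounds
F1 | step 6 | (2E)-1-(2-hydroxy-3,4-dimethoxyphenyl)-3-(3-hydroxy-4,5-dimethoxyphenyl)prop-2-en-1-one | COc1cc(/C=C/C(=O)c2ccc(OC)c(OC)c2O)cc(O)c1OC
F2 | step 5 | prop-2-en-1-yl 3-[3,4-dimethoxy-5-(tosyloxy)phenyl]prop-2-ynoate | C=CCOC(=O)C#Cc1cc(OC)c(OC)c(OS(=O)(=O)c2ccc(C)cc2)c1
F3 | step 5 | prop-2-en-1-yl (2Z)-3-(2,3-dimethoxyphenoxy)-3-[3,4-dimethoxy-5-(tosyloxy)phenyl]prop-2-enoate | COc1cccc(O/C(=C\C(=O)OCC=C)c2cc(OC)c(OC)c(OS(=O)(=O)c3ccc(C)cc3)c2)c1OC
F4 | step 4 | methyl (2Z)-3-iodo-3-[3,4-dimethoxy-5-(tosyloxy)phenyl]prop-2-enoate | COC(=O)/C=C(\I)c1cc(OC)c(OC)c(OS(=O)(=O)c2ccc(C)cc2)c1
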